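Glisoflavone is disconnected across ring A at C4a–C5 and C8–C8a, so that the benzene ring is built last on a preformed ring C that already carries ring B. The 5-methoxy/7-hydroxy pattern of ring A, with the methoxy carbon C5 bonded to C4a beside the C4 carbonyl, maps onto the ketene-acetal carbon and the silyloxy carbon of a 1,1-dimethoxy-3-silyloxybutadiene. One operation on a 3-aryl-5-bromo-4-pyranone therefore forms both ring bonds, and loss of HBr and of the silyl and one methoxy group delivers the aromatic chromone with oxygen functions correctly placed. The precursor is the 4-pyranone bearing bromine at the future C4a and the bis-MOM-protected prenylcatechol ring at C3.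

Key step: step 9

Assumption: atom labels such as C4a, C5 and C8a are those of the chromone product and are used for the same atoms in the pyranone, the diene and the cycloadducts; intermediates 17 and 18 are racemic and lose their stereocentres within step 9.

Step 1
Reactants: 1 4H-pyran-4-one
Product: 2 3,5-dibromo-4H-pyran-4-one
Conditions: Br2 (2.2 equiv), pyridine (4 equiv), CH2Cl2, 0 °C to rt
Reagents that add atoms: bromine, BrBr
Why: Electrophilic bromine adds to each enol-ether double bond of the vinylogous ester and pyridine removes HBr, the standard addition–elimination α-bromination of an enone, which on this symmetrical ring can only end at the 3,5-dibromide.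

Step 2
Reactants: 3 catechol
Product: 4 1,2-bis(methoxymethoxy)benzene
Conditions: MOMCl (2.5 equiv), i-Pr2NEt (3 equiv), CH2Cl2, 0 °C to rt
Reagents that add atoms: chloromethyl methyl ether, COCCl
Why: Williamson-type O-alkylation of both phenols by the reactive α-chloro ether gives the bis-acetal, which protects the catechol and directs the metalation of the next step.

Step 3
Reactants: 4 1,2-bis(methoxymethoxy)benzene; 5 prenyl bromide (1-bromo-3-methylbut-2-ene)
Product: 8 1,2-bis(methoxymethoxy)-3-(3-methylbut-2-en-1-yl)benzene, via aryllithium 6 (not isolated), via arylcopper 7 (not isolated)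
Conditions: n-BuLi (1.1 equiv), THF, 0 °C; CuBr·SMe2 (1.1 equiv), −40 °C; then 5, −40 °C to rt
Reagents that add atoms: none
Why: Directed ortho-metalation by the chelating OMOM group gives the C3 aryllithium, and transmetalation to copper should secure SN2 allylic substitution at the primary carbon of prenyl bromide without allylic transposition.

Step 4
Reactants: 8 1,2-bis(methoxymethoxy)-3-(3-methylbut-2-en-1-yl)benzene
Product: 9 2-[3,4-bis(methoxymethoxy)-5-(3-methylbut-2-en-1-yl)phenyl]-4,4,5,5-tetramethyl-1,3,2-dioxaborolane
Conditions: [Ir(OMe)(cod)]2 (1.5 mol %), 4,4'-di-tert-butyl-2,2'-bipyridine (3 mol %), B2pin2 (1.0 equiv), THF, 50 °C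
Reagents that add atoms: bis(pinacolato)diboron, CC1(C)OB(OC1(C)C)B1OC(C)(C)C(C)(C)O1
Why: Iridium-catalysed C–H borylation is sterically controlled and should take the only ring C–H flanked by two hydrogens (C5, para to the inner OMOM group), while the trisubstituted prenyl alkene is too hindered to be hydroborated at this temperature.

Step 5
Reactants: 2 3,5-dibromo-4H-pyran-4-one (3 equiv); 9 the aryl pinacol boronate
Product: 10 3-[3,4-bis(methoxymethoxy)-5-(3-methylbut-2-en-1-yl)phenyl]-5-bromo-4H-pyran-4-one
Conditions: Pd(dppf)Cl2 (5 mol %), K3PO4 (2 equiv), 1,4-dioxane–H2O (10:1), 60 °C; excess 2 recovered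
Reagents that add atoms: none
Why: Suzuki–Miyaura coupling at the activated α-bromoenone C–Br bond; the excess of the symmetrical dibromide should make mono-arylation dominate and the mild phosphate base should spare the pyranone ring.

Step 6
Reactants: 11 1,1-dichloroethene; 12 acetyl chloride
Product: 14 4,4-dichlorobut-3-en-2-one, via 4,4,4-trichlorobutan-2-one 13 (not isolated)
Conditions: AlCl3 (1.1 equiv), CH2Cl2, 0 °C to rt; ice/HCl quench; crude 13, Et3N, Et2O, 0 °C
Reagents that add atoms: none
Why: Friedel–Crafts-type acylation of the alkene at its CH2 terminus gives the chloride-trapped adduct 13, from which triethylamine removes HCl (E1cB) to leave the conjugated dichloroenone.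

Step 7
Reactants: 14 4,4-dichlorobut-3-en-2-one
Product: 15 4,4-dimethoxybut-3-en-2-one
Conditions: NaOMe (2.2 equiv), MeOH, 0 °C to rt
Reagents that add atoms: sodium methoxide, C[O-].[Na+]
Why: Two successive addition–elimination (vinylic nucleophilic substitution) steps replace both β-chlorides of the enone by methoxide and give the acyl ketene acetal.

Step 8
Reactants: 15 4,4-dimethoxybut-3-en-2-one
Product: 16 1,1-dimethoxy-3-(trimethylsilyloxy)buta-1,3-diene
Conditions: TMSCl, Et3N, ZnCl2 (cat.), toluene, 40 °C; filtration and distillation under reduced pressure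
Reagents that add atoms: chlorotrimethylsilane, C[Si](C)(C)Cl
Why: Soft enolisation of the methyl ketone and O-silylation (silyl enol ether formation) give the cross-conjugated 2-silyloxydiene, the usual way to such dienes from methyl vinyl ketones.

Step 9
Reactants: 10 3-[3,4-bis(methoxymethoxy)-5-(3-methylbut-2-en-1-yl)phenyl]-5-bromo-4H-pyran-4-one; 16 1,1-dimethoxy-3-(trimethylsilyloxy)buta-1,3-diene (3 equiv)
Product: 19 glisoflavone 3',4'-bis(methoxymethyl) ether, via cis cycloadduct 17 (not isolated), via bromo enedione 18 (not isolated)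
Conditions: Eu(fod)3 (5 mol %), toluene, 80 °C, sealed tube; then DBU (3 equiv), MeOH–CH2Cl2, 0 °C to rt; aq. NH4Cl
Reagents that add atoms: none
Why: Proposed new method: the Eu(fod)3-bound bromopyranone is attacked at C8a, its oxygen-bearing β-carbon, by the CH2 terminus of the vinylogous ketene acetal 16, and the α-bromo enolate carbon C4a then bonds to the dimethoxy-stabilised cationic carbon C5, either concertedly as a normal-demand Diels–Alder addition or stepwise as a Mukaiyama–Michael addition followed by a 6-(enolexo)-exo-trig closure of ring A, giving the cis adduct 17. DBU in methanol then cleaves the silyl enol ether, the enolate expels methoxide from C5 (E1cB) to give the vinylogous ester 18, base removes HBr across C4a–C8a, and the resulting ring A dienone tautomerises to the 7-phenol. The C7 ketone of 18 permits reversible retro-oxa-Michael opening of ring C, which has no route to an arene while bromine remains on C4a and so merely epimerises C8a, feeding the trans-fused isomer whose C8a–H and C4a–Br are antiperiplanar for E2. The closest known reaction types are the cycloaddition–dehydrohalogenation of 1,1-dialkoxy-3-silyloxydienes with bromoquinones and the additions of silyloxydienes to chromones carrying an acceptor at C3. No stereocentre survives, so only site and orientation selectivity are needed: bromine lowers the LUMO of the C4a–C8a double bond and stabilises the enolate formed there while the twisted ring B shields C2–C3, and pairing the nucleophilic diene CH2 with the electrophilic C8a places OMe at C5 and OH at C7.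

Step 10
Reactants: 19 glisoflavone 3',4'-bis(methoxymethyl) ether
Product: 20 glisoflavone
Conditions: HCl (1.25 M in MeOH), rt to 40 °C
Reagents that add atoms: none
Why: Acid-catalysed acetal exchange (methanolysis) of the two aryl MOM ethers needs far less acidity than protonation of the trisubstituted alkene, so the ortho-prenylphenol should not close to a chroman and the C5 methyl ether stays intact.

Compound list
1 | 4H-pyran-4-one | O=c1ccocc1 | starting material
2 | 3,5-dibromo-4H-pyran-4-one | O=c1c(Br)cocc1Br | intermediate
3 | catechol (benzene-1,2-diol) | Oc1ccccc1O | starting material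
4 | 1,2-bis(methoxymethoxy)benzene | COCOc1ccccc1OCOC | intermediate
5 | prenyl bromide (1-bromo-3-methylbut-2-ene) | CC(C)=CCBr | starting material
6 | [2,3-bis(methoxymethoxy)phenyl]lithium | [Li]c1cccc(OCOC)c1OCOC | intermediate
7 | [2,3-bis(methoxymethoxy)phenyl]copper | [Cu]c1cccc(OCOC)c1OCOC | intermediate
8 | 1,2-bis(methoxymethoxy)-3-(3-methylbut-2-en-1-yl)benzene | COCOc1cccc(CC=C(C)C)c1OCOC | intermediate
9 | 2-[3,4-bis(methoxymethoxy)-5-(3-methylbut-2-en-1-yl)phenyl]-4,4,5,5-tetramethyl-1,3,2-dioxaborolane | COCOc1cc(B2OC(C)(C)C(C)(C)O2)cc(CC=C(C)C)c1OCOC | intermediate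
10 | 3-[3,4-bis(methoxymethoxy)-5-(3-methylbut-2-en-1-yl)phenyl]-5-bromo-4H-pyran-4-one | O=c1c(Br)cocc1-c1cc(OCOC)c(OCOC)c(CC=C(C)C)c1 | intermediate
11 | 1,1-dichloroethene | C=C(Cl)Cl | starting material
12 | acetyl chloride | CC(=O)Cl | starting material
13 | 4,4,4-trichlorobutan-2-one | CC(=O)CC(Cl)(Cl)Cl | intermediate
14 | 4,4-dichlorobut-3-en-2-one | CC(=O)C=C(Cl)Cl | intermediate
15 | 4,4-dimethoxybut-3-en-2-one | CC(=O)C=C(OC)OC | intermediate
16 | 1,1-dimethoxy-3-(trimethylsilyloxy)buta-1,3-diene | COC(OC)=CC(=C)O[Si](C)(C)C | intermediate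
17 | 3-[3,4-bis(methoxymethoxy)-5-(3-methylbut-2-en-1-yl)phenyl]-4a-bromo-5,5-dimethoxy-7-(trimethylsilyloxy)-4a,5,8,8a-tetrahydro-4H-chromen-4-one, racemic, cis ring fusion (Br at C4a and H at C8a on the same face; one enantiomer drawn) | COC1(OC)C=C(O[Si](C)(C)C)C[C@H]2OC=C(-c3cc(OCOC)c(OCOC)c(CC=C(C)C)c3)C(=O)[C@@]12Br | intermediate
18 | 3-[3,4-bis(methoxymethoxy)-5-(3-methylbut-2-en-1-yl)phenyl]-4a-bromo-5-methoxy-8,8a-dihydro-4H-chromene-4,7(4aH)-dione, racemic, formed cis-fused (one enantiomer drawn) and epimerising at C8a under base | COC1=CC(=O)C[C@H]2OC=C(-c3cc(OCOC)c(OCOC)c(CC=C(C)C)c3)C(=O)[C@@]12Br | intermediate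
19 | glisoflavone 3',4'-bis(methoxymethyl) ether, 3-[3,4-bis(methoxymethoxy)-5-(3-methylbut-2-en-1-yl)phenyl]-7-hydroxy-5-methoxy-4H-chromen-4-one | COc1cc(O)cc2occ(-c3cc(OCOC)c(OCOC)c(CC=C(C)C)c3)c(=O)c12 | intermediate
20 | glisoflavone, 3-[3,4-dihydroxy-5-(3-methylbut-2-en-1-yl)phenyl]-7-hydroxy-5-methoxy-4H-chromen-4-one | COc1cc(O)cc2occ(-c3cc(O)c(O)c(CC=C(C)C)c3)c(=O)c12 | target

Total step count: 10 steps.
Longest linear sequence: 6 steps (catechol 3 → 4 → 8 → 9 → 10 → 19 → 20; steps 2, 3, 4, 5, 9 and 10).

Steps most likely to fail

Step 9 (proposed new method). The vinylogous-ester double bond of the pyranone may be too poor an acceptor, so that the diene oligomerises or hydrolyses before it adds. Addition may also stop after the first C–C bond, or the ring-opened bromodienone may lose its acyl group or transfer its bromine instead of re-closing and eliminating HBr. The fallback uses the established isoflavone assembly; it sets out from boronate 9 and comes back to the route at target 20. Commercial 1-(2,4-dihydroxy-6-methoxyphenyl)ethan-1-one F1 would be protected selectively at the non-chelated 4-hydroxyl (MOMCl, K2CO3, acetone) to give 1-[2-hydroxy-6-methoxy-4-(methoxymethoxy)phenyl]ethan-1-one F2. Condensation with Me2NCH(OMe)2 at 90 °C would give the enaminone (E)-3-(dimethylamino)-1-[2-hydroxy-6-methoxy-4-(methoxymethoxy)phenyl]prop-2-en-1-one F3. Iodine with pyridine in CHCl3 would cyclise it to 3-iodo-5-methoxy-7-(methoxymethoxy)-4H-chromen-4-one F4. Suzuki–Miyaura coupling of F4 with 9 (Pd(dppf)Cl2, K2CO3, dioxane–H2O) would give 3-[3,4-bis(methoxymethoxy)-5-(3-methylbut-2-en-1-yl)phenyl]-5-methoxy-7-(methoxymethoxy)-4H-chromen-4-one F5. The acidic methanolysis of step 10 would then remove all three MOM groups and give 20.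

Step 5. Over-arylation to the 3,5-diaryl pyranone and base-induced opening of the electrophilic dibromopyranone ring during the coupling could erode the mono-coupled product. The fallback replaces statistical control by halogen differentiation; it sets out from 4H-pyran-4-one 1 and comes back at bromopyranone 10. Monobromination (Br2, 1 equiv, pyridine, CH2Cl2) would give 3-bromo-4H-pyran-4-one F6. α-Iodination of the remaining enol-ether double bond by the same addition–elimination logic (ICl, pyridine, CH2Cl2) would give 3-bromo-5-iodo-4H-pyran-4-one F7. Coupling of F7 with one equivalent of 9 at room temperature (Pd(dppf)Cl2, K3PO4) should then occur only at the carbon–iodine bond and deliver 10.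

Step 4. Hydroboration or isomerisation of the prenyl alkene by the iridium hydride and pinacolborane formed during the borylation, or incomplete site control, could consume the arene. The fallback fixes the boron position through a halogen; it sets out from prenyl bromide 5 and comes back at boronate 9. Commercial 3,5-dibromo-2-hydroxybenzaldehyde F8 would undergo Dakin oxidation (H2O2, NaOH) to 3,5-dibromobenzene-1,2-diol F9. MOM protection (MOMCl, i-Pr2NEt) would give 1,5-dibromo-2,3-bis(methoxymethoxy)benzene F10. Bromine–lithium exchange at the bromine ortho to OMOM (n-BuLi, THF, −78 °C), transmetalation with CuBr·SMe2 and alkylation with 5 would give 5-bromo-1,2-bis(methoxymethoxy)-3-(3-methylbut-2-en-1-yl)benzene F11. Miyaura borylation (Pd(dppf)Cl2, B2pin2, KOAc, dioxane, 80 °C) would convert F11 into 9.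

Further compounds
F1 | step 9 | 1-(2,4-dihydroxy-6-methoxyphenyl)ethan-1-one | CC(=O)c1c(O)cc(O)cc1OC
F2 | step 9 | 1-[2-hydroxy-6-methoxy-4-(methoxymethoxy)phenyl]ethan-1-one | CC(=O)c1c(O)cc(OCOC)cc1OC
F3 | step 9 | (E)-3-(dimethylamino)-1-[2-hydroxy-6-methoxy-4-(methoxymethoxy)phenyl]prop-2-en-1-one | CN(C)/C=C/C(=O)c1c(O)cc(OCOC)cc1OC
F4 | step 9 | 3-iodo-5-methoxy-7-(methoxymethoxy)-4H-chromen-4-one | COCOc1cc(OC)c2c(=O)c(I)coc2c1
F5 | step 9 | 3-[3,4-bis(methoxymethoxy)-5-(3-methylbut-2-en-1-yl)phenyl]-5-methoxy-7-(methoxymethoxy)-4H-chromen-4-one | COCOc1cc(OC)c2c(=O)c(-c3cc(OCOC)c(OCOC)c(CC=C(C)C)c3)coc2c1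
F6 | step 5 | 3-bromo-4H-pyran-4-one | O=c1ccocc1Br
F7 | step 5 | 3-bromo-5-iodo-4H-pyran-4-one | O=c1c(Br)cocc1I
F8 | step 4 | 3,5-dibromo-2-hydroxybenzaldehyde | O=Cc1cc(Br)cc(Br)c1O
F9 | step 4 | 3,5-dibromobenzene-1,2-diol | Oc1cc(Br)cc(Br)c1O
F10 | step 4 | 1,5-dibromo-2,3-bis(methoxymethoxy)benzene | COCOc1cc(Br)cc(Br)c1OCOC
F11 | step 4 | 5-bromo-1,2-bis(methoxymethoxy)-3-(3-methylbut-2-en-1-yl)benzene | COCOc1cc(Br)cc(CC=C(C)C)c1OCOC
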